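**Plan**

- Cuts, in retrosynthetic order: (a) the spiro C–O bond between the pyranone 4‑oxygen and C1 of ring C; (b) the C1–carbinol C–C bond; (c) one lactone C–C bond and one ring B C–C bond, both made in a single radical bicyclization; (d) the two new C–C bonds at C6 of (S)‑carvone.
- Forward: ring C is (S)‑carvone. Its isopropenyl methyl is hydroxylated, C6 is made quaternary (methyl, then homoprenyl), and an allylic malonate closes the δ‑lactone and ring B in one Mn/Cu radical cascade that also creates the isopropenyl group. The enone becomes a dienyl triflate, which is joined to a pyridyl‑pyranone aldehyde; the dihydrofuran closes last.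
- Stereochemistry: C5 of carvone is the only imported centre. C6 is set by alkylation anti to the C5 side chain. The ring B methine and the spiro lactone carbon come from the chair transition state of the radical 6‑exo closure. The carbinol is set by a chiral chromium ligand. The spiro ether carbon is set by hydropalladation opposite the axial C6 methyl, then C–O formation with inversion.
- Enabling feature: once H–Pd adds to the C1=C2–C3=C4 diene of ring C, the tertiary carbon C1 is an allyl terminus (C1–C2(Me)–C3). The acidic pyranone 4‑OH sits three atoms away through the carbinol carbon, so only the five‑membered spiro ether can form, and the C2=C3 alkene of the target is left in place.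

Key step: step 16

Remark: ring C is numbered as in carvone (C1 former carbonyl and later spiro carbon, C2 methyl‑bearing, C5 ring‑fusion CH, C6 quaternary); ring B is the new cyclohexane; 5, 8, 13 and 14 are taken as commercial.

Step 1
Reactants: 1 (S)‑(+)‑carvone
Product: 2 (S)‑10‑hydroxycarvone, (5S)‑5‑(3‑hydroxyprop‑1‑en‑2‑yl)‑2‑methylcyclohex‑2‑en‑1‑one
Conditions: SeO2 (cat.), t‑BuOOH, salicylic acid (cat.), CH2Cl2, rt
Reagents that add atoms: tert‑butyl hydroperoxide, CC(C)(C)OO
Why: Riley‑type allylic oxidation (ene reaction, then [2,3]‑sigmatropic shift) should attack the methyl of the electron‑rich 1,1‑disubstituted alkene and leave the electron‑poor enone and the C5 centre untouched.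

Step 2
Reactants: 2 (S)‑10‑hydroxycarvone
Product: 3 (5S)‑5‑[3‑(tert‑butyldimethylsilyloxy)prop‑1‑en‑2‑yl]‑2‑methylcyclohex‑2‑en‑1‑one
Conditions: TBSCl, imidazole, DMF, rt
Reagents that add atoms: tert‑butyldimethylsilyl chloride, CC(C)(C)[Si](C)(C)Cl
Why: Standard silylation of a primary allylic alcohol masks the hydroxyl against the two enolate alkylations that follow.

Step 3
Reactants: 3 silyl ether of 10‑hydroxycarvone
Product: 4 (5S)‑5‑[3‑(tert‑butyldimethylsilyloxy)prop‑1‑en‑2‑yl]‑2,6‑dimethylcyclohex‑2‑en‑1‑one (C6 epimers, 5,6‑trans expected to predominate)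
Conditions: LiN(i‑Pr)2, THF, −78 °C; MeI, −78 to 0 °C
Reagents that add atoms: iodomethane, CI
Why: Kinetic deprotonation at the α′ position C6 gives the cross‑conjugated lithium enolate, which is methylated (enolate alkylation); the C6 epimer ratio does not matter because C6 is enolised again in step 4.

Step 4
Reactants: 4 6‑methyl enone; 5 5‑iodo‑2‑methylpent‑2‑ene
Product: 6 2,6‑dimethyl‑6‑(4‑methylpent‑3‑en‑1‑yl)‑5‑[3‑(tert‑butyldimethylsilyloxy)prop‑1‑en‑2‑yl]cyclohex‑2‑en‑1‑one, new chain trans and methyl cis to the C5 side chain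
Conditions: LiN(i‑Pr)2, THF, −78 °C; DMPU, 5, −78 °C to rt
Reagents that add atoms: none
Why: The fully substituted C6 enolate should be alkylated on the face opposite the C5 side chain (1,2‑induction in enolate alkylation), which fixes the quaternary ring‑fusion carbon with the methyl cis to that side chain.

Step 5
Reactants: 6 quaternary silyl ether
Product: 7 5‑(3‑hydroxyprop‑1‑en‑2‑yl)‑2,6‑dimethyl‑6‑(4‑methylpent‑3‑en‑1‑yl)cyclohex‑2‑en‑1‑one (configuration as in 6)
Conditions: HF·pyridine, pyridine, THF, 0 °C to rt
Reagents that add atoms: none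
Why: Buffered fluoride desilylation frees the primary allylic alcohol without touching the enone or the alkenes.

Step 6
Reactants: 7 allylic alcohol; 8 methyl malonyl chloride (methyl 3‑chloro‑3‑oxopropanoate)
Product: 9 mixed methyl malonate ester of 7
Conditions: pyridine, CH2Cl2, 0 °C
Reagents that add atoms: none
Why: Acylation of the unhindered primary alcohol by the acid chloride installs the 1,3‑dicarbonyl unit needed for oxidative radical generation.

Step 7
Reactants: 9 allylic methyl malonate
Product: 10 tricyclic lactone ester: ring C enone trans‑fused to ring B, which carries an equatorial isopropenyl group and a spiro δ‑lactone (CH2O arm on the same face as the C6 methyl) bearing CO2Me α to the lactone carbonyl (epimers at that carbon)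
Conditions: Mn(OAc)3·2H2O (2.2 equiv), Cu(OAc)2·H2O (1 equiv), degassed AcOH, 60 °C
Reagents that add atoms: none
Why: Oxidative free‑radical cyclization with Mn(OAc)3/Cu(OAc)2: the malonyl radical should close the δ‑lactone 6‑endo onto the 1,1‑disubstituted alkene, the resulting tertiary radical should close ring B 6‑exo onto the trisubstituted alkene through a chair transition state (trans fusion enforced by the trans arms on C5 and C6, radical‑bearing carbon equatorial, lactone CH2O arm expected axial beside the C6 methyl), and divalent copper should oxidise the final tertiary radical to the isopropenyl group.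

Step 8
Reactants: 10 tricyclic lactone ester
Product: 11 tricyclic lactone enone (ring C enone, ring B, spiro δ‑lactone, isopropenyl)
Conditions: LiCl, H2O, DMSO, 150 °C
Reagents that add atoms: none
Why: Krapcho dealkoxycarbonylation removes the methyl ester by chloride attack at its methyl group and loss of CO2; the neopentyl lactone CH2–O bond is too hindered to compete.

Step 9
Reactants: 11 tricyclic lactone enone
Product: 12 ring C dienyl triflate (C1 trifloxy, C1=C2 and C3=C4 double bonds)
Conditions: Tf2O, 2,6‑di‑tert‑butyl‑4‑methylpyridine, CH2Cl2, 0 °C to rt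
Reagents that add atoms: trifluoromethanesulfonic anhydride, O=S(=O)(OS(=O)(=O)C(F)(F)F)C(F)(F)F
Why: O‑Sulfonylation of the extended dienol (dienyl triflate formation from an enone) can only enolise toward C4 because C6 is quaternary.

Step 10
Reactants: 13 2,2,6‑trimethyl‑4H‑1,3‑dioxin‑4‑one; 14 nicotinoyl chloride hydrochloride
Product: 15 2,2‑dimethyl‑6‑[2‑oxo‑2‑(pyridin‑3‑yl)ethyl]‑4H‑1,3‑dioxin‑4‑one
Conditions: LiN(SiMe3)2 (3.2 equiv), THF, −78 °C; then 14, −78 to 0 °C; aq. NH4Cl
Reagents that add atoms: none
Why: The lithium dienolate of the dioxinone is acylated at its γ‑carbon by the acid chloride (vinylogous Claisen‑type acylation); the extra base covers the hydrochloride and the acidic product.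

Step 11
Reactants: 15 keto dioxinone
Product: 17 4‑hydroxy‑6‑(pyridin‑3‑yl)‑2H‑pyran‑2‑one, via acylketene 16 (not isolated)
Conditions: toluene, 110 °C
Reagents that add atoms: none
Why: Thermal retro‑[4+2] loss of acetone gives an acylketene that is trapped by the oxygen of its own enolised ketone to form the 4‑hydroxy‑2‑pyranone.

Step 12
Reactants: 17 4‑hydroxy‑6‑(pyridin‑3‑yl)‑2H‑pyran‑2‑one
Product: 18 4‑chloro‑2‑oxo‑6‑(pyridin‑3‑yl)‑2H‑pyran‑3‑carbaldehyde
Conditions: POCl3, DMF, 0 to 60 °C; aq. NaOAc
Reagents that add atoms: N,N‑dimethylformamide, CN(C)C=O; phosphoryl chloride, O=P(Cl)(Cl)Cl; water, O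
Why: Vilsmeier–Haack chloroformylation formylates the nucleophilic C3 and converts the vinylogous acid hydroxyl into chloride, as known for 4‑hydroxy‑2‑pyranones and 4‑hydroxycoumarins.

Step 13
Reactants: 18 4‑chloro‑3‑formylpyranone
Product: 19 2‑oxo‑6‑(pyridin‑3‑yl)‑4‑[2‑(trimethylsilyl)ethoxy]‑2H‑pyran‑3‑carbaldehyde
Conditions: Me3SiCH2CH2OH, Et3N, CH2Cl2, 0 °C to rt
Reagents that add atoms: 2‑(trimethylsilyl)ethanol, C[Si](C)(C)CCO
Why: Addition–elimination at the vinylogous acid chloride replaces chloride by a fluoride‑cleavable ether that keeps the 4‑oxygen non‑acidic during the chromium coupling.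

Step 14
Reactants: 12 ring C dienyl triflate; 19 pyranone aldehyde
Product: 20 (R)‑carbinol: 3‑[(R)‑hydroxy(ring C dien‑1‑yl)methyl]‑6‑(pyridin‑3‑yl)‑4‑[2‑(trimethylsilyl)ethoxy]‑2H‑pyran‑2‑one
Conditions: CrCl2, NiCl2 (cat.), valinol‑derived oxazoline–sulfonamide ligand (enantiomer giving the R carbinol), Et3N, THF, rt
Reagents that add atoms: none
Why: Nozaki–Hiyama–Kishi coupling (nickel‑catalysed formation of the dienylchromium species and its addition to the aldehyde) tolerates lactone, pyranone and pyridine, and the carbinol stereocentre should be set by the chiral sulfonamide ligand on trivalent chromium.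

Step 15
Reactants: 20 (R)‑carbinol
Product: 21 tert‑butyldimethylsilyl ether of 20
Conditions: TBSOTf, 2,6‑lutidine, CH2Cl2, −78 to 0 °C
Reagents that add atoms: tert‑butyldimethylsilyl trifluoromethanesulfonate, CC(C)(C)[Si](C)(C)OS(=O)(=O)C(F)(F)F
Why: Silylation of the hindered bis‑allylic alcohol blocks its loss (vinylogous dehydration to an alkylidene pyrandione) once the pyranone hydroxyl is freed.

Step 16
Reactants: 21 silyl ether
Product: 23 spiro dihydrofuro[3,2‑c]pyranone silyl ether (the O‑TBS ether of the target), via hydroxypyranone diene 22 (not isolated)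
Conditions: Bu4NF (1.05 equiv), THF, 0 °C; then PhCO2H (1.2 equiv), Pd(PPh3)4 (10 mol %), toluene, 60 °C
Reagents that add atoms: none
Why: Proposed new method: fluoride removes the trimethylsilylethyl group; benzoic acid then protonates zerovalent palladium to a divalent palladium hydride, which should add to the less hindered C3=C4 alkene of the ring C diene (H to C4) on the face opposite the axial C6 methyl to give an η3‑allylpalladium over C3–C2–C1, and the pyranone oxygen attacks the tertiary terminus C1 from outside, anti to palladium. The closest known reaction types are palladium‑hydride‑catalysed hydroalkoxylation and hydroamination of 1,3‑dienes by acidic pronucleophiles, and Tsuji–Trost O‑allylation by phenols and carboxylates. The dihydrofuran closes in the 5‑exo mode at the proximal allyl terminus; the only alternative, attack at C3, would need a bridged seven‑membered ether. The spiro stereocentre is controlled by the face of hydropalladation followed by inversion, which should place oxygen on the methyl‑bearing face as the target requires; the R carbinol puts its silyloxy group beside sp2 C2 and not beside quaternary C6 in this closure (matched). The step needs chemoselectivity for the conjugated diene over the isopropenyl group, which palladium hydride addition to dienes provides, and regioselectivity for H at C4, which the fully substituted C1 and the ring‑size constraint secure.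

Step 17
Reactants: 23 spiro silyl ether
Product: 24 target (CNP0126103.3)
Conditions: Bu4NF, AcOH, THF, rt
Reagents that add atoms: none
Why: Buffered fluoride desilylation frees the secondary alcohol, which has no β‑hydrogen and cannot eliminate, while the lactone and the tertiary allylic ether are left alone.

**Compound list**

1 | (S)‑(+)‑carvone | O=C1C(C)=CC[C@H](C(C)=C)C1 | starting material
2 | (S)‑10‑hydroxycarvone | O=C1C(C)=CC[C@H](C(=C)CO)C1 | intermediate
3 | TBS ether of 2 | O=C1C(C)=CC[C@H](C(=C)CO[Si](C)(C)C(C)(C)C)C1 | intermediate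
4 | 6‑methyl derivative of 3 (5,6‑trans epimer drawn) | O=C1C(C)=CC[C@H](C(=C)CO[Si](C)(C)C(C)(C)C)[C@H]1C | intermediate
5 | 5‑iodo‑2‑methylpent‑2‑ene | CC(C)=CCCI | starting material
6 | 6‑methyl‑6‑homoprenyl silyl ether (chain trans to C5 side chain) | O=C1C(C)=CC[C@H](C(=C)CO[Si](C)(C)C(C)(C)C)[C@@]1(C)CCC=C(C)C | intermediate
7 | allylic alcohol from 6 | O=C1C(C)=CC[C@H](C(=C)CO)[C@@]1(C)CCC=C(C)C | intermediate
8 | methyl malonyl chloride | COC(=O)CC(Cl)=O | starting material
9 | mixed methyl malonate of 7 | O=C1C(C)=CC[C@H](C(=C)COC(=O)CC(=O)OC)[C@@]1(C)CCC=C(C)C | intermediate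
10 | tricyclic α‑(methoxycarbonyl) spiro δ‑lactone enone | O=C1C(C)=CC[C@H]2[C@@]1(C)CC[C@@H](C(C)=C)[C@]23CC(C(=O)OC)C(=O)OC3 | intermediate
11 | tricyclic spiro δ‑lactone enone | O=C1C(C)=CC[C@H]2[C@@]1(C)CC[C@@H](C(C)=C)[C@]23CCC(=O)OC3 | intermediate
12 | ring C dienyl triflate | O=S(=O)(OC1=C(C)C=C[C@H]2[C@@]1(C)CC[C@@H](C(C)=C)[C@]23CCC(=O)OC3)C(F)(F)F | intermediate
13 | 2,2,6‑trimethyl‑4H‑1,3‑dioxin‑4‑one | CC1=CC(=O)OC(C)(C)O1 | starting material
14 | nicotinoyl chloride hydrochloride | Cl.O=C(Cl)c1cccnc1 | starting material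
15 | 2,2‑dimethyl‑6‑[2‑oxo‑2‑(pyridin‑3‑yl)ethyl]‑4H‑1,3‑dioxin‑4‑one | CC1(C)OC(CC(=O)c2cccnc2)=CC(=O)O1 | intermediate
16 | acylketene, 3,5‑dioxo‑5‑(pyridin‑3‑yl)pent‑1‑en‑1‑one (not isolated) | O=C=CC(=O)CC(=O)c1cccnc1 | intermediate
17 | 4‑hydroxy‑6‑(pyridin‑3‑yl)‑2H‑pyran‑2‑one | O=c1cc(O)cc(-c2cccnc2)o1 | intermediate
18 | 4‑chloro‑2‑oxo‑6‑(pyridin‑3‑yl)‑2H‑pyran‑3‑carbaldehyde | O=Cc1c(Cl)cc(-c2cccnc2)oc1=O | intermediate
19 | 2‑oxo‑6‑(pyridin‑3‑yl)‑4‑[2‑(trimethylsilyl)ethoxy]‑2H‑pyran‑3‑carbaldehyde | O=Cc1c(OCC[Si](C)(C)C)cc(-c2cccnc2)oc1=O | intermediate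
20 | (R)‑dienyl pyranonyl carbinol | O=c1oc(-c2cccnc2)cc(OCC[Si](C)(C)C)c1[C@H](O)C1=C(C)C=C[C@H]2[C@@]1(C)CC[C@@H](C(C)=C)[C@]23CCC(=O)OC3 | intermediate
21 | TBS ether of 20 | O=c1oc(-c2cccnc2)cc(OCC[Si](C)(C)C)c1[C@H](O[Si](C)(C)C(C)(C)C)C1=C(C)C=C[C@H]2[C@@]1(C)CC[C@@H](C(C)=C)[C@]23CCC(=O)OC3 | intermediate
22 | 4‑hydroxypyranone diene silyl ether (not isolated) | O=c1oc(-c2cccnc2)cc(O)c1[C@H](O[Si](C)(C)C(C)(C)C)C1=C(C)C=C[C@H]2[C@@]1(C)CC[C@@H](C(C)=C)[C@]23CCC(=O)OC3 | intermediate
23 | spiro dihydrofuropyranone silyl ether | C=C(C)[C@@H]1CC[C@]2(C)[C@H](CC=C(C)[C@@]23Oc2cc(-c4cccnc4)oc(=O)c2[C@@H]3O[Si](C)(C)C(C)(C)C)[C@@]12CCC(=O)OC2 | intermediate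
24 | CNP0126103.3 | C=C(C)[C@@H]1CC[C@]2(C)[C@H](CC=C(C)[C@@]23Oc2cc(-c4cccnc4)oc(=O)c2[C@@H]3O)[C@@]12CCC(=O)OC2 | target

**Totals**

Total steps: 17. Longest linear sequence: 13 steps (steps 1–9 and 14–17).

**Steps most likely to fail**

Step 16. Hydropalladation of the hindered ring C diene may be slow or may run as diene isomerisation. C–O formation may go through an inner‑sphere path and deliver oxygen to the wrong face. Reversible ionisation of the tertiary allylic pyranonyl ether may scramble the spiro centre. Fallback with known chemistry, setting out from 11 and returning at 23: conjugate reduction of 11 with LiBH(s‑Bu)3 at −78 °C and trapping of the enolate with PhNTf2 gives the tetrasubstituted ring C enol triflate F1. Nozaki–Hiyama–Kishi coupling of F1 with 19 under the conditions of step 14 gives the allylic carbinol F2, which is silylated (TBSOTf, 2,6‑lutidine) to the silyl ether F3. Bu4NF frees the hydroxypyranone F4. Iodoetherification (I2, NaHCO3, MeCN, 0 °C) then forms the same C–O bond by 5‑exo attack of the pyranone oxygen anti to an iodonium ion on the face away from the axial methyl, giving the tertiary iodide F5. DBU in toluene removes HI toward the ring CH2 and returns 23.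

Step 7. The first ring closure through the ester tether may be sluggish. Trivalent manganese may oxidise the intermediate tertiary radical before ring B closes. Facial selectivity at the spiro lactone carbon may be poor, and the final oxidative elimination may not be regioselective. Fallback setting out from 7 and returning at 11: esterification of 7 with iodoacetic acid (DCC, DMAP) gives the iodoacetate F6. Iodine‑atom‑transfer bicyclisation (Bu3SnSnBu3 cat., sunlamp, benzene, 80 °C) runs the 6‑endo/6‑exo sequence without any oxidant and gives the tertiary iodide F7. DBU then eliminates HI to give 11, so that steps 6–8 are replaced.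

Step 14. Reagent control of the carbinol configuration may be overridden by the neighbouring quaternary centre, and coupling at the hindered dienyl triflate may be slow. Fallback setting out from 12 and 19 and returning at 20: coupling without chiral ligand (CrCl2, NiCl2 cat., DMF) gives 20 mixed with its carbinol epimer F8. Dess–Martin oxidation of the mixture gives the dienyl pyranonyl ketone F9. Corey–Bakshi–Shibata reduction (oxazaborolidine enantiomer chosen for the R carbinol, catecholborane, −78 °C) returns 20.

**Further compounds**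

F1 | step 16 | ring C enol triflate (C1=C2 only) | O=S(=O)(OC1=C(C)CC[C@H]2[C@@]1(C)CC[C@@H](C(C)=C)[C@]23CCC(=O)OC3)C(F)(F)F
F2 | step 16 | allylic carbinol from F1 and 19 | O=c1oc(-c2cccnc2)cc(OCC[Si](C)(C)C)c1[C@H](O)C1=C(C)CC[C@H]2[C@@]1(C)CC[C@@H](C(C)=C)[C@]23CCC(=O)OC3
F3 | step 16 | TBS ether of F2 | O=c1oc(-c2cccnc2)cc(OCC[Si](C)(C)C)c1[C@H](O[Si](C)(C)C(C)(C)C)C1=C(C)CC[C@H]2[C@@]1(C)CC[C@@H](C(C)=C)[C@]23CCC(=O)OC3
F4 | step 16 | 4‑hydroxypyranone from F3 | O=c1oc(-c2cccnc2)cc(O)c1[C@H](O[Si](C)(C)C(C)(C)C)C1=C(C)CC[C@H]2[C@@]1(C)CC[C@@H](C(C)=C)[C@]23CCC(=O)OC3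
F5 | step 16 | tertiary iodide spiro ether | C=C(C)[C@@H]1CC[C@]2(C)[C@H](CC[C@](C)(I)[C@@]23Oc2cc(-c4cccnc4)oc(=O)c2[C@@H]3O[Si](C)(C)C(C)(C)C)[C@@]12CCC(=O)OC2
F6 | step 7 | iodoacetate of 7 | O=C1C(C)=CC[C@H](C(=C)COC(=O)CI)[C@@]1(C)CCC=C(C)C
F7 | step 7 | tricyclic lactone enone with 2‑iodopropan‑2‑yl group | O=C1C(C)=CC[C@H]2[C@@]1(C)CC[C@@H](C(C)(C)I)[C@]23CCC(=O)OC3
F8 | step 14 | carbinol epimer of 20 | O=c1oc(-c2cccnc2)cc(OCC[Si](C)(C)C)c1[C@@H](O)C1=C(C)C=C[C@H]2[C@@]1(C)CC[C@@H](C(C)=C)[C@]23CCC(=O)OC3
F9 | step 14 | dienyl pyranonyl ketone | O=c1oc(-c2cccnc2)cc(OCC[Si](C)(C)C)c1C(=O)C1=C(C)C=C[C@H]2[C@@]1(C)CC[C@@H](C(C)=C)[C@]23CCC(=O)OC3
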